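At early times each substrate that reacts costs one reagent, and each bis adduct formed later costs one more. Full bis adduct takes two reagent per substrate and the flask holds 1.10 equiv, so reagent is the limiting reagent. Bis adduct is not read; it is what the readings leave missing.

| flask | substrate | reagent | remark | time |
|---|---|---|---|---|
| Thursday's | 0.013 M | 1.1 equiv | run made earlier |  |
| Wednesday's | 0.030 M | 1.1 equiv | run made earlier |  |
| Sunday's | 0.020 M | 0.55 equiv | run made earlier |  |
| flask | 0.020 M | 1.10 equiv |  | 30 min |

| run | time / min | substrate / % | mono adduct / % | other mono adduct / % |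
|---|---|---|---|---|
| Thursday's | 4.00 | 86.7 | 7.3 | 5.9 |
| Thursday's | 10.0 | 71.3 | 13.0 | 10.1 |
| Thursday's | 20.0 | 57.1 | 17.2 | 13.9 |
| Thursday's | 30.0 | 48.6 | 19.0 | 15.6 |
| Wednesday's | 4.00 | 73.4 | 11.6 | 9.6 |
| Wednesday's | 10.0 | 53.8 | 20.3 | 15.2 |
| Wednesday's | 20.0 | 38.5 | 26.0 | 15.6 |
| Wednesday's | 30.0 | 32.5 | 28.0 | 16.2 |
| Sunday's | 4.00 | 89.7 | 5.4 | 4.0 |
| Sunday's | 10.0 | 79.0 | 10.0 | 8.2 |
| Sunday's | 20.0 | 70.0 | 13.9 | 10.9 |
| Sunday's | 30.0 | 65.3 | 15.4 | 12.9 |

(standard deviation of a reading: 0.5 percentage points)

1. substrate at 30 min, in percent of the substrate charged
2. mono adduct at 30 min, in percent of the substrate charged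
3. other mono adduct at 30 min, in percent of the substrate charged
4. bis adduct at 30 min, in percent of the substrate charged

Concentration first. By hand, substrate and reagent must meet, so a stronger charge should lose substrate faster, and Wednesday's run does: 32.5% remains at 30.0 min, less than Thursday's 48.6%.

Time should count the same way, so concentration times time is my clock. The flask's 0.020 M for 30 min equals Wednesday's 0.030 M for 20.0 min, at the same equivalents. I therefore commit to that reading: substrate 38.5%, mono adduct 26.0%, other mono adduct 15.6%, bis adduct 19.9%. Substrate lost there is 61.5%, so p reads 1.32: p is the reagent price, reagent spent per substrate lost.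

Reagent last. By hand, less of it should lower the price, since the second addition needs reagent too. Sunday's run at 0.55 equiv reads 1.18 at 30.0 min, below p, but it has also lost 34.7% of its substrate, so reagent is not the one thing that differs. For the flask, p on that loss spends 81.4% of the substrate charge in reagent, leaving 26.0% of the reagent's own charge.

The forecast starts from the same point but holds that “longer real time seems to favour bis a little”, and gives substrate 39%, mono adduct 25%, other mono adduct 15.2%, bis adduct 20.8%.

The flask gives substrate 39.5%, mono adduct 23.2%, other mono adduct 16.0%, bis adduct 21.2%.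

    mono adduct → over-reaction product (k = 9.30 × 10⁻⁵ /min)
    crystals ⇌ mono adduct, rate k2*(cs2 - [mono adduct]) while solid is left; crystals form when [mono adduct] > cs2 (solubility = 2.00 mM, k = 0.790 /min)
    substrate + reagent → mono adduct + released group (k = 1.50 /M/min)
    reagent + mono adduct → bis adduct + released group (k = 3.20 /M/min)
    substrate + reagent → other mono adduct + released group (k = 1.20 /M/min)
    reagent + other mono adduct → bis adduct + released group (k = 2.80 /M/min)

My p on the flask's loss leaves 27.4% of the reagent; the flask holds 26%. Two steps acting together explain a part of why the flask's mono adduct stands at 23.2%, reagent carrying it on to bis adduct and substrate also going to other mono adduct: the flask run without the first step gives 35.0% and without the second 33.9%, and 39.5% of its substrate is still unreacted. Bis adduct shifts by 5 points with reagent at 0.913 equiv or 1.28 equiv, or time at 20.5 min or 44.7 min.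

The neighbour at 0.034 M keeps 30.4% of its substrate, and p on the substrate it has lost leaves 16.3% of the reagent; that flask holds 14%.

All runs were computed for an exercise, noise included.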